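## Retrosynthetic overview

1. Target 18 (3R,5R ring, 2S,4R side chain; ring methyls cis, side-chain methyls anti) ⇐ C3–CH2CO2H bond: catalyst-controlled addition of a bis-silyl ketene acetal to the peroxycarbenium ion from dioxolanyl acetate 16.
2. Dioxolanol 15 ⇐ 2-methyleneoxetane 13 by a stereoinvertive perhydrolytic ring expansion (oxetane → 1,2-dioxolane), which forms the only ring of the target and sets C5.
3. 13 ⇐ β-lactone 12 (carbonyl methylenation) ⇐ epoxide 11 (ring-expansion carbonylation) ⇐ methyl ketone 10 (asymmetric methylene transfer).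
4. 10 ⇐ two Cu-catalysed asymmetric conjugate additions (8-phenyloctyl Grignard to methyl crotonate; MeMgBr to enone 9); the chain comes from styrene, 1,6-dibromohexane and methyl crotonate.
5. Ring order: oxirane → oxetan-2-one → 2-methyleneoxetane → 1,2-dioxolane.

Assumption: in each catalytic asymmetric step the catalyst enantiomer named is the one taken to give the configuration drawn; if the observed sense is the opposite, its antipode is used.

## Route

Step 1
Reactants: 1 styrene; 2 1,6-dibromohexane (4 equiv)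
Product: 4 (8-bromooctyl)benzene, via 9-(2-phenylethyl)-9-borabicyclo[3.3.1]nonane 3 (not isolated)
Conditions: 9-BBN-H, THF, rt; then 2, Pd(OAc)2 (4 mol %), PCy3 (8 mol %), K3PO4·H2O, THF, rt
Reagents that add atoms: none
Why: anti-Markovnikov hydroboration of styrene followed by an alkyl–alkyl Suzuki–Miyaura coupling with a primary alkyl bromide, the excess of dibromide keeping the coupling at one end; no stereocenter is formed.

Step 2
Reactants: 4 (8-bromooctyl)benzene; 5 methyl (E)-but-2-enoate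
Product: 7 methyl (3R)-3-methyl-11-phenylundecanoate, via (8-phenyloctyl)magnesium bromide 6 (not isolated)
Conditions: Mg, Et2O, reflux; then 5, CuBr·SMe2 (1 mol %), (S)-1-[(R)-2-(diphenylphosphino)ferrocenyl]ethyldicyclohexylphosphine (1.2 mol %), t-BuOMe, −75 °C
Reagents that add atoms: none
Why: Cu-catalysed asymmetric conjugate addition of a primary alkyl Grignard reagent to an (E)-crotonate, in which the ferrocenyl diphosphine controls the face of C3 and sets the (R) methyl stereocenter.

Step 3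
Reactants: 7 methyl (3R)-3-methyl-11-phenylundecanoate
Product: 9 (3E,6R)-6-methyl-14-phenyltetradec-3-en-2-one, via (3R)-3-methyl-11-phenylundecanal 8 (not isolated)
Conditions: i-Bu2AlH (1.1 equiv), CH2Cl2, −78 °C; then Ph3P=CHC(O)CH3, −78 °C → 40 °C
Reagents that add atoms: (acetylmethylene)triphenylphosphorane, CC(=O)C=P(c1ccccc1)(c1ccccc1)c1ccccc1
Why: low-temperature half-reduction of the ester gives an aluminium hemiacetal that releases aldehyde 8 on warming, where it is trapped by the stabilised ylide in an E-selective Wittig olefination; the β-stereocenter is not enolisable.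

Step 4
Reactants: 9 (3E,6R)-6-methyl-14-phenyltetradec-3-en-2-one
Product: 10 (4S,6R)-4,6-dimethyl-14-phenyltetradecan-2-one
Conditions: MeMgBr (1.2 equiv), CuBr·SMe2 (5 mol %), (S)-1-[(R)-2-(diphenylphosphino)ferrocenyl]ethyldicyclohexylphosphine (6 mol %), t-BuOMe, −75 °C
Reagents that add atoms: methylmagnesium bromide, C[Mg]Br
Why: Cu-catalysed asymmetric conjugate addition of MeMgBr to a linear (E)-enone under catalyst control sets C4 as (S); the same ligand enantiomer as in step 2 gives the anti-1,3-dimethyl array because the roles of nucleophile and β-substituent are exchanged.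

Step 5
Reactants: 10 (4S,6R)-4,6-dimethyl-14-phenyltetradecan-2-one
Product: 11 (2S)-2-[(2S,4R)-2,4-dimethyl-12-phenyldodecyl]-2-methyloxirane
Conditions: Me3S(O)I, NaH, THF, 65 °C; then 10, LaLi3[(S)-1,1'-binaphthalene-2,2'-diolate]3 (5 mol %), (2,4,6-(MeO)3C6H2)3P=O (5 mol %), 5 Å MS, THF, rt
Reagents that add atoms: trimethylsulfoxonium iodide, C[S+](C)(C)=O.[I-]
Why: catalytic asymmetric Corey–Chaykovsky methylene transfer to a methyl ketone, in which the La/Li binaphthoxide differentiates CH3 from the CH2R arm and delivers CH2 to the Re face, giving the (S)-epoxide independently of the remote methyl centres.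

Step 6
Reactants: 11 (2S)-2-[(2S,4R)-2,4-dimethyl-12-phenyldodecyl]-2-methyloxirane
Product: 12 (4S)-4-[(2S,4R)-2,4-dimethyl-12-phenyldodecyl]-4-methyloxetan-2-one
Conditions: [(ClTPP)Al(THF)2][Co(CO)4] (2 mol %; ClTPP = 5,10,15,20-tetrakis(4-chlorophenyl)porphyrinate), CO (60 bar), THF, 40 °C
Reagents that add atoms: carbon monoxide, [C-]#[O+]
Why: ring-expansion carbonylation in which [Co(CO)4]− opens the Al-activated epoxide at the CH2 terminus, CO inserts and the tertiary alkoxide closes onto the acyl cobalt, so the quaternary C–O bond is untouched and its configuration is retained.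

Step 7
Reactants: 12 (4S)-4-[(2S,4R)-2,4-dimethyl-12-phenyldodecyl]-4-methyloxetan-2-one
Product: 13 (2S)-2-[(2S,4R)-2,4-dimethyl-12-phenyldodecyl]-2-methyl-4-methylideneoxetane
Conditions: Cp2TiMe2 (2.5 equiv), toluene, 75 °C, dark; basic alumina
Reagents that add atoms: dimethyltitanocene, C[Ti](C)(C1C=CC=C1)C1C=CC=C1
Why: Petasis methylenation of the strained lactone carbonyl through Cp2Ti=CH2 gives the 2-methyleneoxetane without touching any stereocenter.

Step 8
Reactants: 13 (2S)-2-[(2S,4R)-2,4-dimethyl-12-phenyldodecyl]-2-methyl-4-methylideneoxetane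
Product: 15 (3RS,5R)-5-[(2S,4R)-2,4-dimethyl-12-phenyldodecyl]-3,5-dimethyl-1,2-dioxolan-3-ol, via (4R,6S,8R)-4-hydroperoxy-4,6,8-trimethyl-16-phenylhexadecan-2-one 14 (not isolated)
Conditions: anhydrous H2O2 in Et2O (3 equiv), Me3SiOTf (10 mol %), Et2O, −78 → −40 °C; NaHCO3 quench
Reagents that add atoms: hydrogen peroxide, OO
Why: Proposed new method: acid released from Me3SiOTf/H2O2 C-protonates the exocyclic enol ether to a 2-methyloxetan-2-ylium ion, whose C4–O bond is activated by ring strain and by a neutral methyl ketone leaving group, and H2O2 attacks the quaternary carbon anti to the departing oxygen (loose SN2, inversion, (S) → (4R)) to give hydroperoxy ketone 14, which closes to the peroxyhemiketal, so the oxetane is expanded to the 1,2-dioxolane with its ring oxygen becoming the 3-OH; the closest known reactions are the Me3SiOTf-mediated invertive perhydrolysis of 2,2-disubstituted oxetanes to 3-hydroperoxy alkanols and the nucleophilic C4 opening of 2-methyleneoxetanes with release of a ketone enolate.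

Step 9
Reactants: 15 (3RS,5R)-5-[(2S,4R)-2,4-dimethyl-12-phenyldodecyl]-3,5-dimethyl-1,2-dioxolan-3-ol
Product: 16 (3RS,5R)-5-[(2S,4R)-2,4-dimethyl-12-phenyldodecyl]-3,5-dimethyl-1,2-dioxolan-3-yl acetate
Conditions: Ac2O, pyridine, DMAP (5 mol %), CH2Cl2, 0 °C
Reagents that add atoms: acetic anhydride, CC(=O)OC(C)=O
Why: DMAP-catalysed O-acetylation locks the peroxyhemiketal in its ring form; both C3 epimers are carried on because C3 becomes planar in the next step, and C5 has no α-hydrogen and is not affected.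

Step 10
Reactants: 16 (3RS,5R)-5-[(2S,4R)-2,4-dimethyl-12-phenyldodecyl]-3,5-dimethyl-1,2-dioxolan-3-yl acetate
Product: 18 2-[(3R,5R)-5-[(2S,4R)-2,4-dimethyl-12-phenyldodecyl]-3,5-dimethyl-1,2-dioxolan-3-yl]acetic acid, via trimethylsilyl 2-[(3R,5R)-5-[(2S,4R)-2,4-dimethyl-12-phenyldodecyl]-3,5-dimethyl-1,2-dioxolan-3-yl]acetate 17 (not isolated)
Conditions: CH2=C(OSiMe3)2 (2 equiv), confined (S,S)-imidodiphosphorimidate Brønsted acid built from two 3,3'-bis[3,5-bis(trifluoromethyl)phenyl]-BINOL units with N-triflyl groups (2 mol %), toluene, −78 °C; then aq. citric acid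
Reagents that add atoms: ketene bis(trimethylsilyl) acetal, C=C(O[Si](C)(C)C)O[Si](C)(C)C
Why: Proposed new method: the silylated imidodiphosphorimidate formed from the acid and the ketene acetal abstracts acetate from either C3 epimer of 16 to give one planar 1,2-dioxolan-3-ylium (peroxycarbenium) ion paired with the confined chiral anion, which blocks one face so that the ketene acetal adds to C3 on the face cis to the C5 side chain (catalyst control, (3R)), and the silyl ester 17 is cleaved on work-up; the closest known reactions are imidodiphosphorimidate-catalysed additions of silyl ketene acetals to cyclic oxocarbenium ions from ketone-derived lactol acetates and achiral Lewis-acid-mediated additions of silyl ketene acetals to 3-acyloxy- and 3-alkoxy-1,2-dioxolanes.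

## Compound list

1 | styrene | C=Cc1ccccc1 | starting material
2 | 1,6-dibromohexane | BrCCCCCCBr | starting material
3 | 9-(2-phenylethyl)-9-borabicyclo[3.3.1]nonane | C(Cc1ccccc1)B1C2CCCC1CCC2 | intermediate
4 | (8-bromooctyl)benzene | BrCCCCCCCCc1ccccc1 | intermediate
5 | methyl (E)-but-2-enoate | C/C=C/C(=O)OC | starting material
6 | (8-phenyloctyl)magnesium bromide | Br[Mg]CCCCCCCCc1ccccc1 | intermediate
7 | methyl (3R)-3-methyl-11-phenylundecanoate | C[C@H](CCCCCCCCc1ccccc1)CC(=O)OC | intermediate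
8 | (3R)-3-methyl-11-phenylundecanal | C[C@H](CCCCCCCCc1ccccc1)CC=O | intermediate
9 | (3E,6R)-6-methyl-14-phenyltetradec-3-en-2-one | C[C@H](CCCCCCCCc1ccccc1)C/C=C/C(C)=O | intermediate
10 | (4S,6R)-4,6-dimethyl-14-phenyltetradecan-2-one | C[C@H](CCCCCCCCc1ccccc1)C[C@H](C)CC(C)=O | intermediate
11 | (2S)-2-[(2S,4R)-2,4-dimethyl-12-phenyldodecyl]-2-methyloxirane | C[C@H](CCCCCCCCc1ccccc1)C[C@H](C)C[C@@]1(C)CO1 | intermediate
12 | (4S)-4-[(2S,4R)-2,4-dimethyl-12-phenyldodecyl]-4-methyloxetan-2-one | C[C@H](CCCCCCCCc1ccccc1)C[C@H](C)C[C@@]1(C)CC(=O)O1 | intermediate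
13 | (2S)-2-[(2S,4R)-2,4-dimethyl-12-phenyldodecyl]-2-methyl-4-methylideneoxetane | C[C@H](CCCCCCCCc1ccccc1)C[C@H](C)C[C@@]1(C)CC(=C)O1 | intermediate
14 | (4R,6S,8R)-4-hydroperoxy-4,6,8-trimethyl-16-phenylhexadecan-2-one | C[C@H](CCCCCCCCc1ccccc1)C[C@H](C)C[C@](C)(CC(C)=O)OO | intermediate
15 | (3RS,5R)-5-[(2S,4R)-2,4-dimethyl-12-phenyldodecyl]-3,5-dimethyl-1,2-dioxolan-3-ol | C[C@H](CCCCCCCCc1ccccc1)C[C@H](C)C[C@]1(C)CC(C)(O)OO1 | intermediate
16 | (3RS,5R)-5-[(2S,4R)-2,4-dimethyl-12-phenyldodecyl]-3,5-dimethyl-1,2-dioxolan-3-yl acetate | C[C@H](CCCCCCCCc1ccccc1)C[C@H](C)C[C@]1(C)CC(C)(OC(C)=O)OO1 | intermediate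
17 | trimethylsilyl 2-[(3R,5R)-5-[(2S,4R)-2,4-dimethyl-12-phenyldodecyl]-3,5-dimethyl-1,2-dioxolan-3-yl]acetate | C[C@H](CCCCCCCCc1ccccc1)C[C@H](C)C[C@]1(C)C[C@](C)(CC(=O)O[Si](C)(C)C)OO1 | intermediate
18 | 2-[(3R,5R)-5-[(2S,4R)-2,4-dimethyl-12-phenyldodecyl]-3,5-dimethyl-1,2-dioxolan-3-yl]acetic acid | C[C@H](CCCCCCCCc1ccccc1)C[C@H](C)C[C@]1(C)C[C@](C)(CC(=O)O)OO1 | target

## Step count and risks

Total step count: 10. Longest linear sequence: 10.

Steps most likely to fail:

Step 8 (new perhydrolytic ring expansion). The oxocarbenium ion may ionise fully (loss of configuration at C5, elimination), or H2O2 may add at C2 instead of C4. The fallback uses known chemistry and sets out from 13. Hydrogenation of the enol ether (H2, Pd/C, EtOAc, trace Et3N) gives (2S,4RS)-2-[(2S,4R)-2,4-dimethyl-12-phenyldodecyl]-2,4-dimethyloxetane F1. The established Me3SiOTf/ethereal H2O2 opening at the tertiary oxetane carbon (inversion, −78 °C) then gives (2RS,4R,6S,8R)-4-hydroperoxy-4,6,8-trimethyl-16-phenylhexadecan-2-ol F2. The hydroperoxide is masked with 2-methoxypropene/PPTS as (2RS,4R,6S,8R)-4-[(2-methoxypropan-2-yl)peroxy]-4,6,8-trimethyl-16-phenylhexadecan-2-ol F3. Dess–Martin oxidation gives (4R,6S,8R)-4-[(2-methoxypropan-2-yl)peroxy]-4,6,8-trimethyl-16-phenylhexadecan-2-one F4, and aqueous acetic acid unmasks the hydroperoxide, which closes through 14 and comes back to the route at 15.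

Step 10 (new catalyst-controlled peroxycarbenium addition). The chiral anion may not override the small substrate bias, or the strong acid may fragment the peroxide. The fallback uses known chemistry and sets out from 16. A stoichiometric achiral Lewis acid (Me3SiOTf or TiCl4, CH2Cl2, −78 °C) with 1-methoxy-1-(trimethylsilyloxy)ethene gives methyl 2-[(3R,5R)-5-[(2S,4R)-2,4-dimethyl-12-phenyldodecyl]-3,5-dimethyl-1,2-dioxolan-3-yl]acetate F5 together with its epimer methyl 2-[(3S,5R)-5-[(2S,4R)-2,4-dimethyl-12-phenyldodecyl]-3,5-dimethyl-1,2-dioxolan-3-yl]acetate F6. The two are separated by preparative HPLC, and F5 is saponified (LiOH, THF/H2O, 0 °C), coming back to the route at 18.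

Step 6 (carbonylation of a hindered 2,2-disubstituted epoxide). Meinwald rearrangement to an aldehyde or slow turnover may intervene. The fallback sets out from 11. Opening at the CH2 terminus with vinylmagnesium bromide/CuI gives (4R,6S,8R)-4,6,8-trimethyl-16-phenylhexadec-1-en-4-ol F7. Ozonolysis (O3, CH2Cl2, −78 °C; Me2S) gives (3S,5S,7R)-3-hydroxy-3,5,7-trimethyl-15-phenylpentadecanal F8, and Pinnick oxidation (NaClO2, NaH2PO4, 2-methyl-2-butene) gives (3S,5S,7R)-3-hydroxy-3,5,7-trimethyl-15-phenylpentadecanoic acid F9. Carboxyl-activating lactonisation (PhSO2Cl, pyridine, 0 °C; retention at the carbinol carbon) comes back to the route at 12.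

## Further compounds

F1 | step 8 | (2S,4RS)-2-[(2S,4R)-2,4-dimethyl-12-phenyldodecyl]-2,4-dimethyloxetane | C[C@H](CCCCCCCCc1ccccc1)C[C@H](C)C[C@@]1(C)CC(C)O1
F2 | step 8 | (2RS,4R,6S,8R)-4-hydroperoxy-4,6,8-trimethyl-16-phenylhexadecan-2-ol | C[C@H](CCCCCCCCc1ccccc1)C[C@H](C)C[C@](C)(CC(C)O)OO
F3 | step 8 | (2RS,4R,6S,8R)-4-[(2-methoxypropan-2-yl)peroxy]-4,6,8-trimethyl-16-phenylhexadecan-2-ol | C[C@H](CCCCCCCCc1ccccc1)C[C@H](C)C[C@](C)(CC(C)O)OOC(C)(C)OC
F4 | step 8 | (4R,6S,8R)-4-[(2-methoxypropan-2-yl)peroxy]-4,6,8-trimethyl-16-phenylhexadecan-2-one | C[C@H](CCCCCCCCc1ccccc1)C[C@H](C)C[C@](C)(CC(C)=O)OOC(C)(C)OC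
F5 | step 10 | methyl 2-[(3R,5R)-5-[(2S,4R)-2,4-dimethyl-12-phenyldodecyl]-3,5-dimethyl-1,2-dioxolan-3-yl]acetate | C[C@H](CCCCCCCCc1ccccc1)C[C@H](C)C[C@]1(C)C[C@](C)(CC(=O)OC)OO1
F6 | step 10 | methyl 2-[(3S,5R)-5-[(2S,4R)-2,4-dimethyl-12-phenyldodecyl]-3,5-dimethyl-1,2-dioxolan-3-yl]acetate | C[C@H](CCCCCCCCc1ccccc1)C[C@H](C)C[C@]1(C)C[C@@](C)(CC(=O)OC)OO1
F7 | step 6 | (4R,6S,8R)-4,6,8-trimethyl-16-phenylhexadec-1-en-4-ol | C[C@H](CCCCCCCCc1ccccc1)C[C@H](C)C[C@@](C)(CC=C)O
F8 | step 6 | (3S,5S,7R)-3-hydroxy-3,5,7-trimethyl-15-phenylpentadecanal | C[C@H](CCCCCCCCc1ccccc1)C[C@H](C)C[C@@](C)(CC=O)O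
F9 | step 6 | (3S,5S,7R)-3-hydroxy-3,5,7-trimethyl-15-phenylpentadecanoic acid | C[C@H](CCCCCCCCc1ccccc1)C[C@H](C)C[C@@](C)(CC(=O)O)O
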